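The turnover, one passage of a molecule over the free catalyst, was the unit I counted in.

    target + free catalyst ⇌ isomer of the product A + free catalyst, rate k1*[free catalyst]*[target] forward; the back reaction follows from the equilibrium constant (K1 = 0.404, k1 = 0.0550 /M/min)
    starting material + free catalyst ⇌ target + free catalyst, rate k2*[starting material]*[free catalyst] forward; the back reaction follows from the equilibrium constant (K2 = 0.58, k2 = 1.84 /M/min)
    isomer of the product B + free catalyst ⇌ starting material + free catalyst, rate k3*[free catalyst]*[isomer of the product B] forward; the back reaction follows from the equilibrium constant (k3 = 0.158 /M/min)
    starting material + free catalyst → spent catalyst (k4 = 0.0246 /M/min)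
    isomer of the product A ⇌ isomer of the product B (K5 = 0.49, k5 = 2.90 × 10⁻⁵ /min)

in all of them: free catalyst 2.2 mM

|  | starting material | time | remark |
|---|---|---|---|
| Friday's | 20 mM (fed, over 16.0 d) | 20 d | a stirred flask in which starting material is dosed at a steady rate over 16.0 d without added volume, worked up at 20 d |
| Wednesday's | 20 mM | 20 d | everything together in a closed stirred flask, run for 20 d |
| Tuesday's | 20 mM |  | a single well-mixed tank run continuously and read at steady state, 20 d in it on average |

- the stated concentrations are those of everything mixed, before any reaction; amounts are the same in each set-up
- the feed brings no volume worth counting
- run time (Friday's): 20 d

- the set-up with the highest amount of target at the outlet or at the end, in percent of the starting material put in ("none" if the first two lie within 2 percentage points) (Friday's / Wednesday's / Tuesday's / none)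
- amount of target at the outlet or at the end, in percent of the starting material put in, Friday's
- amount of target at the outlet or at the end, in percent of the starting material put in, Wednesday's
- amount of target at the outlet or at the end, in percent of the starting material put in, Tuesday's

The main step (starting material to target) and the death step (starting material plus free catalyst to spent catalyst) run on the same two concentrations, so the ratio of their forward rates is a plain count: 74.8 forward main turnovers per catalyst lost. The charge of catalyst therefore offers 165 mM of turnover against 20 mM of starting material. Once the main step has equilibrated, the leak from target to isomer of the product A gets 1.30 forward turnovers per catalyst lost.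

I bracketed the flask with two extremes. In both I let the death step take 2.2 mM of starting material. If the main step equilibrates and the isomers stay empty, target is 32.7%. If both isomers equilibrate as well, it is 26.8%. I reckoned that in Wednesday's closed flask free catalyst lasts about 2.23 d, less than the 4.0 d forward half-life of target with the catalyst as charged, so I expected the leak to start but not to finish. I committed to the middle, 29.7%.

In Friday's dosed flask [starting material] climbs with the feed, so I used 8.45 d, the catalyst life under feed, the time in which free catalyst falls by a factor of e. At 16.9 d, twice that life, free catalyst is by this reckoning down to 0.0403 mM and the main step needs 3.44 d to relax, so I took this as the window in which feed gets served. It outlasts the dosing time of 16.0 d, which puts Friday's in the same bracket. I did not reckon Tuesday's tank.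

The forecast gave 27.5% for Friday's, 27.7% for Wednesday's and 28.8% for Tuesday's, with best none, on the ground that “Dosing changes little”. My middle stood higher than its figure for Wednesday's.

The simulation gave 29.0% for Friday's, 28.1% for Wednesday's and 28.9% for Tuesday's, so best is none, as forecast. At the end of Friday's feed free catalyst stood at 5.52% of its charge. The forecast's verdict needs Friday's to stay near Wednesday's. Friday's answer had moved by 5 points at a charge of 39.3 mM of starting material, and there the reckoned window is 12.1 d, shorter than the dosing.

For Friday's neighbour, charged with 80 mM, I reckoned a life of 4.22 d, so a window that closes after 42.2 mM of feed, which gives about 18.4% target with the isomers empty. Computed, it ended at 16.2%, with 77.7% starting material left.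

(All constants are invented.)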